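## Analysis of the target

Lobophynin B is a cembranoid: a 14-membered carbocycle (labelled C1 to C14) fused through C1 and C2 to a 2,5-dihydrofuran completed by the ring oxygen, C16H2 and C15, with C15 carrying the acetoxymethyl carbon C17. C1=C15 is therefore a tetrasubstituted alkene shared by both rings. The carbocycle also holds two (E)-trisubstituted alkenes, C3=C4(CH3) and C11=C12(CH3), and a trisubstituted oxirane at C7–C8 with the methyl on C8. There are three stereocentres: C2 (R), a doubly allylic ether methine, and the oxirane carbons C7 (R) and C8 (R), on which the bonds to C6 and C9 are trans. C2 and C7 are separated by four sp2 or methylene carbons, so neither can direct the other and each needs its own absolute control. The sensitive sites are the acid-labile oxirane, the ionisable C2–O bond (C2–H also turns acidic once C1 or C15 carries a carbonyl group), the dihydrofuran, which can aromatise, and the allylic acetate, which zerovalent palladium or hard nucleophiles would attack. The hard parts are the ring-fusion alkene with two different CH2O arms, the remote stereocentres and the closure of the large ring. The strategy rests on the oxirane: a quaternary C8 (CH3, C9) beside a CH carbon C7, with C6 and C9 trans, is what results when a C9 nucleophile adds to a C8 methyl ketone bearing chlorine on C7 and the alkoxide then displaces the chloride with inversion.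

## Retrosynthetic reasoning

**Acetate last.** The C17–O acetyl bond of 29 is cut first, giving alcohol 28 and its silyl ether 27. An allylic acetate on C17 would not be safe under palladium catalysis or organometallic reagents, so C17 travels as a robust silyl ether and the ester is put on in the final step.

**C1–C14.** In 27 the only ring bond that joins an sp2 carbon of the furan to an unfunctionalised CH2 is C1–C14. Cutting it gives the open-chain bromide 25, whose terminal C13=C14 vinyl group can be hydroborated (alkylborane 26) and coupled to the C1 bromide. The closure makes no stereocentre, lies far from the oxirane and C2, and leaves the C11=C12 geometry untouched.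

**C8–C9 and the oxirane (key disconnection).** Cutting C8–C9 and the O–C7 bond of 25 leads to the Grignard reagent 22 (used as organocerium 23) and the α-chloro methyl ketone 18, through chlorohydrin 24. This divides the molecule into halves of similar size and lets one stereocentre, the C7 chloride, set both oxirane centres: C8 by dipole-controlled addition, C7 by inversion on closure. The forward step must add to the ketone without enolising it and must take the Cornforth, not a chelated, pathway.

**The chloro ketone.** Ketone 18 is traced to chlorohydrin 17 and the α-chloro aldehyde 16, which comes from aldehyde 15 by catalytic enantioselective α-chlorination. This is the one place where C7 is set by a catalyst alone. Aldehyde 15 derives from alcohol 14 and the doubly silylated 13, whose two silyl groups differ enough to free C8 alone.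

**The dihydrofuran.** An oxa-Michael/Dieckmann annulation of an α-hydroxy ester followed by enol triflation would give a C1 enol triflate with C17 as an ester in few steps, but it was set aside. In that series C2–H is α to a carbonyl group, allylic and α to oxygen, so the alkoxide conditions of the annulation would racemise C2. In the resulting enol triflate C2–H stays γ-acidic, and the β-triflyloxy enoate is an addition–elimination acceptor for the organometal of the key step. The same positions are therefore carried as less reactive spectators: bromine on C1 and a silyl ether on C17. The ring O–C16 bond of 12 (the alcohol under 13) is cut to give the alkylidene oxetane 11. Both CH2O arms on C15 are then identical, the tetrasubstituted alkene has no geometry to control, and the C2 hydroxyl can only open the arm cis to it. The C2–O bond is never activated.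

**C2 and C2–C3.** The carbinol 11 is reached by catalyst-controlled reduction of dienone 10, itself from the racemic alcohol 9. Cutting C2–C3 of 9 gives the bromo enal 4 and the alkenyl alanate 8, made via alane 7 by carboalumination of alkyne 6. That step fixes the (E)-C3=C4 geometry and installs the C4 methyl at once.

**Building blocks.** Enal 4 comes from the dibromoalkene 2 (via the lithiated species 3) and this from oxetan-3-one 1. Alkyne 6 is the silyl ether of hex-5-yn-1-ol 5. Grignard reagent 22 comes from bromide 21, the ring-opened product of carbinol 20, made from cyclopropyl methyl ketone 19.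

## Alternatives that were turned down

**Alternative 1:** The C1–C2 bond is cut and replaced by an O–C16 ether bridge, so the carbocycle is reached from the 17-membered propargyl allyl ether A1 (C3≡C4 still an alkyne). In the forward step a chiral lithium amide removes a propargylic proton at C2 and the anion undergoes a [2,3]-Wittig shift onto C1. This breaks O–C16 and contracts the ring to the propargylic alcohol A2 with an exocyclic C15=C16 methylene.
- For it: the large ring is closed by an easy etherification, no sp2–sp3 coupling is needed at C1–C14, and one ordered intramolecular event forms a C–C bond and the C2 carbinol. On ring closure it is the stronger plan.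
- Against it: the oxirane is already present when the amide base is used, and such bases isomerise epoxides to allylic alcohols. The base must set C2 in a flexible large ring whose only stereocentres are five bonds away. C1 is made as a stereocentre only to be flattened again.
- Step economy: A2 is far from the target. The alkyne must still become the (E)-methyl alkene, and the exocyclic alkene must move into the ring while O–C16 is re-formed.
- Comparison: the chosen route gives up the easy closure but has the heterocycle in its final oxidation state before cyclisation, sets both oxirane centres in one predictable step, and needs two steps after ring closure.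

**Alternative 2:** C1–C14 and C15–C16 are cut together. The magnesium alkoxide of propargylic alcohol A3 directs CuI-catalysed anti-addition of Grignard reagent A4 to C1. The C15 alkenylmagnesium is carboxylated and lactonises onto the C2 oxygen, giving butenolide A5 with C16 as a carbonyl group.
- For it, and better than the chosen route on these points: the geometry of the tetrasubstituted alkene is fixed by the magnesium chelate, C2 sits in a propargylic alcohol whose configuration is never at risk, and the core forms in one flask where the chosen route needs eight steps to reach bromide 13.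
- Against it: the lactone carbonyl must be reduced to CH2 beside the ionisable C2–O bond. The ring must still be closed at C5–C6 between two allylic carbons, with SN2/SN2′ and E/Z ambiguity. The oxirane must be introduced late on a macrocycle with three trisubstituted alkenes and no handle for site or face selection. A4 is needed in excess.
- Comparison: the chosen route is weaker on the furan but answers what this plan leaves open, namely how C7 and C8 are controlled.

**Alternative 3:** O–C16 and C15–C17 are cut last. The carbocycle is closed first as allenol A6 (C1 bearing the vinylidene C15=C16H2, C2 a free hydroxyl). Pd(OAc)2 with a quinone reoxidant under carbon monoxide in methanol triggers 5-endo attack of the C2 hydroxyl on C16; the C15 alkenylpalladium inserts CO and is methanolysed to ester A7.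
- For it: heterocycle and C17 form in one step on a preformed ring, no C1 halide or C17 protecting group is needed, and A7 is two steps from the target. Its step economy after the key step equals that of the chosen plan.
- Against it: the difficulty moves into A6, a 14-membered ring with an exocyclic allene beside a carbinol that must be set relative to a remote oxirane. Divalent palladium, acid released in the cycle and methanol meet an acid-labile oxirane and two trisubstituted alkenes. The ester in A7 makes C2–H γ-acidic.
- Comparison: the chosen route keeps every stereocentre-forming step on acyclic material under catalyst or dipole control and closes the ring at a bond with no stereochemical consequence.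

Key step: step 17

Assumption: the facial sense of the oxazaborolidine reduction (step 6) and of the enamine-catalysed chlorination (step 11) is taken from the usual models for these catalysts; if either runs the other way, the catalyst antipode is used and nothing else changes.

Abbreviations: TBS = tert-butyldimethylsilyl, TBDPS = tert-butyldiphenylsilyl, DMP = Dess–Martin periodinane, CSA = camphor-10-sulfonic acid, NCS = N-chlorosuccinimide, 9-BBN = 9-borabicyclo[3.3.1]nonane, dppf = 1,1′-bis(diphenylphosphino)ferrocene.

## Route

Step 1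
Reactants: 1 oxetan-3-one
Product: 2 3-(dibromomethylidene)oxetane
Conditions: CBr4, PPh3, CH2Cl2, 0 °C → rt
Reagents that add atoms: carbon tetrabromide, BrC(Br)(Br)Br
Why: Ramirez dibromo-olefination (first stage of the Corey–Fuchs sequence) of a strained, electrophilic ketone. Both CH2O arms are identical, so the future C1=C15 alkene has no geometry to control.

Step 2
Reactants: 2 3-(dibromomethylidene)oxetane
Product: 4 2-bromo-2-(oxetan-3-ylidene)acetaldehyde, via lithiated bromoalkene 3 (not isolated)
Conditions: n-BuLi, THF/Et2O, −105 °C; DMF, → −78 °C; H2O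
Reagents that add atoms: N,N-dimethylformamide, CN(C)C=O
Why: Bromine–lithium exchange on a gem-dibromoalkene gives an α-bromoalkenyllithium that is stable below −100 °C (Fritsch–Buttenberg–Wiechell migration is slow for alkyl groups) and is formylated by DMF. The retained bromine is the later coupling handle on C1.

Step 3
Reactants: 5 hex-5-yn-1-ol
Product: 6 tert-butyl(hex-5-yn-1-yloxy)dimethylsilane
Conditions: TBSCl, imidazole, DMF, rt
Reagents that add atoms: tert-butyldimethylsilyl chloride, CC(C)(C)[Si](C)(C)Cl
Why: Standard silylation of a primary alcohol; the ether tolerates organoaluminium and organolithium reagents and is later removed selectively.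

Step 4
Reactants: 6 tert-butyl(hex-5-yn-1-yloxy)dimethylsilane; 4 2-bromo-2-(oxetan-3-ylidene)acetaldehyde
Product: 9 rac-(3E)-1-bromo-8-{[tert-butyl(dimethyl)silyl]oxy}-4-methyl-1-(oxetan-3-ylidene)oct-3-en-2-ol, via alkenylalane 7 (not isolated), via lithium alanate 8 (not isolated)
Conditions: Me3Al, Cp2ZrCl2 (cat.), CH2Cl2, rt; volatiles removed; n-BuLi, THF/hexane, −78 °C; 4, −78 → −20 °C; H2O
Reagents that add atoms: trimethylaluminium, C[Al](C)C
Why: Negishi zirconium-catalysed carboalumination adds CH3 and Al syn across the terminal alkyne with methyl on the internal carbon, which fixes the (E)-C3=C4 geometry. The lithium alanate transfers its alkenyl group 1,2 to the aldehyde; C2 is formed racemic and is corrected in steps 5 and 6.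

Step 5
Reactants: 9 rac-(3E)-1-bromo-8-{[tert-butyl(dimethyl)silyl]oxy}-4-methyl-1-(oxetan-3-ylidene)oct-3-en-2-ol
Product: 10 (3E)-1-bromo-8-{[tert-butyl(dimethyl)silyl]oxy}-4-methyl-1-(oxetan-3-ylidene)oct-3-en-2-one
Conditions: DMP, NaHCO3, CH2Cl2, 0 °C
Reagents that add atoms: none
Why: Buffered Dess–Martin oxidation of a bis-allylic alcohol; neutral conditions leave the oxetane, silyl ether and alkenyl bromide untouched.

Step 6
Reactants: 10 (3E)-1-bromo-8-{[tert-butyl(dimethyl)silyl]oxy}-4-methyl-1-(oxetan-3-ylidene)oct-3-en-2-one
Product: 11 (2R,3E)-1-bromo-8-{[tert-butyl(dimethyl)silyl]oxy}-4-methyl-1-(oxetan-3-ylidene)oct-3-en-2-ol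
Conditions: (S)-2-methyl-CBS-oxazaborolidine, catecholborane, toluene, −78 °C
Reagents that add atoms: none
Why: CBS reduction. The α-bromo, fully substituted alkylidene arm is α-branched and twisted out of conjugation and should act as the large group, the C3 alkenyl arm (α-CH) as the small one, so hydride goes to the face that gives the (R)-carbinol at C2. Catecholborane at −78 °C keeps the reduction 1,2.

Step 7
Reactants: 11 (2R,3E)-1-bromo-8-{[tert-butyl(dimethyl)silyl]oxy}-4-methyl-1-(oxetan-3-ylidene)oct-3-en-2-ol
Product: 12 [(5R)-4-bromo-5-[(1E)-6-{[tert-butyl(dimethyl)silyl]oxy}-2-methylhex-1-en-1-yl]-2,5-dihydrofuran-3-yl]methanol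
Conditions: CSA (10 mol%), CH2Cl2, 0 °C
Reagents that add atoms: none
Why: Acid-catalysed intramolecular opening of an oxetane by a hydroxyl group (5-exo-tet, as in known oxetane-to-tetrahydrofuran openings). Only the oxetane CH2 cis to C2 can be reached in the alkene plane, so O–C16 forms regiospecifically and the other arm is released as C17H2OH. The C2–O bond is not broken, so C2 keeps its configuration.

Step 8
Reactants: 12 [(5R)-4-bromo-5-[(1E)-6-{[tert-butyl(dimethyl)silyl]oxy}-2-methylhex-1-en-1-yl]-2,5-dihydrofuran-3-yl]methanol
Product: 13 tert-butyl({(5R)-4-bromo-5-[(1E)-6-{[tert-butyl(dimethyl)silyl]oxy}-2-methylhex-1-en-1-yl]-2,5-dihydrofuran-3-yl}methoxy)diphenylsilane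
Conditions: TBDPSCl, imidazole, DMF, rt
Reagents that add atoms: tert-butyldiphenylsilyl chloride, CC(C)(C)[Si](Cl)(c1ccccc1)c1ccccc1
Why: Silylation of the primary allylic alcohol; the TBDPS ether withstands organometallic reagents, carbonate and palladium and is far more acid-stable than the TBS ether at C8.

Step 9
Reactants: 13 tert-butyl({(5R)-4-bromo-5-[(1E)-6-{[tert-butyl(dimethyl)silyl]oxy}-2-methylhex-1-en-1-yl]-2,5-dihydrofuran-3-yl}methoxy)diphenylsilane
Product: 14 (5E)-6-[(2R)-3-bromo-4-({[tert-butyl(diphenyl)silyl]oxy}methyl)-2,5-dihydrofuran-2-yl]-5-methylhex-5-en-1-ol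
Conditions: HF·pyridine, pyridine, THF, 0 °C
Reagents that add atoms: none
Why: Buffered HF·pyridine cleaves a primary alkyl TBS ether much faster than a TBDPS ether, and the medium does not ionise the doubly allylic C2–O bond.

Step 10
Reactants: 14 (5E)-6-[(2R)-3-bromo-4-({[tert-butyl(diphenyl)silyl]oxy}methyl)-2,5-dihydrofuran-2-yl]-5-methylhex-5-en-1-ol
Product: 15 (5E)-6-[(2R)-3-bromo-4-({[tert-butyl(diphenyl)silyl]oxy}methyl)-2,5-dihydrofuran-2-yl]-5-methylhex-5-enal
Conditions: DMP, NaHCO3, CH2Cl2, 0 °C → rt
Reagents that add atoms: none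
Why: Dess–Martin oxidation of a primary alcohol to the aldehyde without over-oxidation or alkene isomerisation.

Step 11
Reactants: 15 (5E)-6-[(2R)-3-bromo-4-({[tert-butyl(diphenyl)silyl]oxy}methyl)-2,5-dihydrofuran-2-yl]-5-methylhex-5-enal
Product: 16 (2S,5E)-6-[(2R)-3-bromo-4-({[tert-butyl(diphenyl)silyl]oxy}methyl)-2,5-dihydrofuran-2-yl]-2-chloro-5-methylhex-5-enal
Conditions: NCS, (2R,5R)-2,5-diphenylpyrrolidine (10 mol%), CH2Cl2, 0 °C; pentane, filtration
Reagents that add atoms: N-chlorosuccinimide, O=C1CCC(=O)N1Cl
Why: Enamine-catalysed α-chlorination: the C2-symmetric amine forms the (E)-enamine and shields one face, so NCS chlorinates C7 to the (S)-chloride. The aldehyde is configurationally labile and is used at once without chromatography.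

Step 12
Reactants: 16 (2S,5E)-6-[(2R)-3-bromo-4-({[tert-butyl(diphenyl)silyl]oxy}methyl)-2,5-dihydrofuran-2-yl]-2-chloro-5-methylhex-5-enal
Product: 17 (3S,6E)-7-[(2R)-3-bromo-4-({[tert-butyl(diphenyl)silyl]oxy}methyl)-2,5-dihydrofuran-2-yl]-3-chloro-6-methylhept-6-en-2-ol (mixture at the carbinol carbon)
Conditions: MeMgBr, Et2O, −78 °C; H2O
Reagents that add atoms: methylmagnesium bromide, C[Mg]Br
Why: 1,2-Addition to the very electrophilic α-chloro aldehyde at −78 °C. The new carbinol centre is erased in step 13, and a cold quench avoids epoxide closure and epimerisation at C7.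

Step 13
Reactants: 17 (3S,6E)-7-[(2R)-3-bromo-4-({[tert-butyl(diphenyl)silyl]oxy}methyl)-2,5-dihydrofuran-2-yl]-3-chloro-6-methylhept-6-en-2-ol
Product: 18 (3S,6E)-7-[(2R)-3-bromo-4-({[tert-butyl(diphenyl)silyl]oxy}methyl)-2,5-dihydrofuran-2-yl]-3-chloro-6-methylhept-6-en-2-one
Conditions: DMP, NaHCO3, CH2Cl2, 0 °C
Reagents that add atoms: none
Why: Buffered Dess–Martin oxidation gives the α-chloro methyl ketone under non-basic conditions that should not enolise it, so C7 is preserved.

Step 14
Reactants: 19 cyclopropyl methyl ketone
Product: 20 2-cyclopropylbut-3-en-2-ol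
Conditions: CH2=CHMgBr, THF, 0 °C; H2O
Reagents that add atoms: vinylmagnesium bromide, C=C[Mg]Br
Why: Grignard addition to a ketone gives the tertiary cyclopropyl vinyl carbinol needed for the ring-opening rearrangement.

Step 15
Reactants: 20 2-cyclopropylbut-3-en-2-ol
Product: 21 (3E)-6-bromo-3-methylhexa-1,3-diene
Conditions: 48% aq HBr, 0 °C
Reagents that add atoms: hydrogen bromide, Br
Why: Julia cyclopropylcarbinyl-to-homoallyl rearrangement: ionisation of the carbinol and bromide attack on a cyclopropane CH2 open the ring to the trisubstituted alkene. The (E)-isomer is expected to predominate and is purified by fractional distillation.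

Step 16
Reactants: 21 (3E)-6-bromo-3-methylhexa-1,3-diene
Product: 22 [(3E)-4-methylhexa-3,5-dien-1-yl]magnesium bromide
Conditions: Mg, THF, rt; titrated and used directly
Reagents that add atoms: magnesium, [Mg]
Why: Magnesium insertion into a primary homoallylic bromide; the open homoallyl form is favoured over the cyclopropylmethyl isomer, and the solution is used fresh to preserve the alkene geometry.

Step 17
Reactants: 22 [(3E)-4-methylhexa-3,5-dien-1-yl]magnesium bromide; 18 (3S,6E)-7-[(2R)-3-bromo-4-({[tert-butyl(diphenyl)silyl]oxy}methyl)-2,5-dihydrofuran-2-yl]-3-chloro-6-methylhept-6-en-2-one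
Product: 25 (2R)-3-bromo-4-({[tert-butyl(diphenyl)silyl]oxy}methyl)-2-[(1E)-2-methyl-4-{(2R,3R)-3-methyl-3-[(3E)-4-methylhexa-3,5-dien-1-yl]oxiran-2-yl}but-1-en-1-yl]-2,5-dihydrofuran, via organocerium reagent 23 (not isolated), via tertiary chlorohydrin 24 (not isolated)
Conditions: CeCl3 (anhydrous), THF, −78 °C; 18, −78 °C; H2O; then K2CO3, MeOH, 0 °C → rt
Reagents that add atoms: none
Why: Transmetalation of 22 to cerium gives the weakly basic, oxophilic organocerium 23, which should add to the C8 carbonyl of 18 faster than it enolises it; the closest known reaction type is the Cornforth halohydrin synthesis from α-chloro ketones and Grignard reagents. In the reactive conformer the C7–Cl and C8=O dipoles are opposed (Cornforth; polar Felkin–Anh predicts the same face) and C9 enters past the C7 hydrogen and not past the C6 chain, which sets C8 as (R) in chlorohydrin 24. After a cold aqueous quench (the metal alkoxide is not warmed, to avoid a semipinacol shift), carbonate in methanol deprotonates the tertiary alcohol; its oxygen is antiperiplanar to chloride and closes the oxirane by 3-exo-tet SN2 displacement with inversion at C7, (S) to (R). Because C9 entered on the side of H-7, C9 and C6 end up trans on the oxirane. C7 is controlled by the chlorination catalyst of step 11 and C8 by C7 through the dipole-controlled transition state; C2 is too remote to interfere. The step needs chemoselectivity for the ketone, which the inert alkenyl bromide and silyl ethers allow at −78 °C, and Cornforth rather than chelation selectivity, which the poorly chelating, strongly dipolar chlorine secures.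

Step 18
Reactants: 25 (2R)-3-bromo-4-({[tert-butyl(diphenyl)silyl]oxy}methyl)-2-[(1E)-2-methyl-4-{(2R,3R)-3-methyl-3-[(3E)-4-methylhexa-3,5-dien-1-yl]oxiran-2-yl}but-1-en-1-yl]-2,5-dihydrofuran
Product: 27 O-TBDPS-deacetyl-lobophynin B (14-membered ring closed at C1–C14), via alkylborane 26 (not isolated)
Conditions: 9-BBN, THF, rt; then slow addition to PdCl2(dppf), AsPh3, Cs2CO3, DMF/THF/H2O, 50 °C (about 1 mM)
Reagents that add atoms: none
Why: 9-BBN hydroborates only the terminal C13=C14 bond and places boron on C14. Intramolecular B-alkyl Suzuki–Miyaura coupling with the C1 bromide under high dilution forms C1–C14 and the ring without creating a stereocentre. The carbonate base spares the oxirane, and C17 is a silyl ether, not an allylic ester that zerovalent palladium could ionise.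

Step 19
Reactants: 27 O-TBDPS-deacetyl-lobophynin B
Product: 28 deacetyl-lobophynin B (C17 primary allylic alcohol)
Conditions: TBAF, THF, 0 °C → rt
Reagents that add atoms: none
Why: Fluoride cleaves the silyl ether under conditions that leave the oxirane and the dihydrofuran intact.

Step 20
Reactants: 28 deacetyl-lobophynin B
Product: 29 lobophynin B
Conditions: Ac2O, pyridine, DMAP (cat.), CH2Cl2, 0 °C → rt
Reagents that add atoms: acetic anhydride, CC(=O)OC(C)=O
Why: DMAP-catalysed acetylation of the primary allylic alcohol under mild basic conditions completes the target.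

## Compound list

1 | oxetan-3-one | O=C1COC1 | starting material
2 | 3-(dibromomethylidene)oxetane | BrC(Br)=C1COC1 | intermediate
3 | 3-[bromo(lithio)methylidene]oxetane | [Li]C(Br)=C1COC1 | intermediate
4 | 2-bromo-2-(oxetan-3-ylidene)acetaldehyde | O=CC(Br)=C1COC1 | intermediate
5 | hex-5-yn-1-ol | C#CCCCCO | starting material
6 | tert-butyl(hex-5-yn-1-yloxy)dimethylsilane | C#CCCCCO[Si](C)(C)C(C)(C)C | intermediate
7 | dimethyl[(1E)-6-{[tert-butyl(dimethyl)silyl]oxy}-2-methylhex-1-en-1-yl]alane | C[Al](C)/C=C(\C)CCCCO[Si](C)(C)C(C)(C)C | intermediate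
8 | lithium butyl(dimethyl)[(1E)-6-{[tert-butyl(dimethyl)silyl]oxy}-2-methylhex-1-en-1-yl]alanate | [Li+].CCCC[Al-](C)(C)/C=C(\C)CCCCO[Si](C)(C)C(C)(C)C | intermediate
9 | rac-(3E)-1-bromo-8-{[tert-butyl(dimethyl)silyl]oxy}-4-methyl-1-(oxetan-3-ylidene)oct-3-en-2-ol | CC(C)(C)[Si](C)(C)OCCCC/C(C)=C/C(O)C(Br)=C1COC1 | intermediate
10 | (3E)-1-bromo-8-{[tert-butyl(dimethyl)silyl]oxy}-4-methyl-1-(oxetan-3-ylidene)oct-3-en-2-one | CC(C)(C)[Si](C)(C)OCCCC/C(C)=C/C(=O)C(Br)=C1COC1 | intermediate
11 | (2R,3E)-1-bromo-8-{[tert-butyl(dimethyl)silyl]oxy}-4-methyl-1-(oxetan-3-ylidene)oct-3-en-2-ol | CC(C)(C)[Si](C)(C)OCCCC/C(C)=C/[C@@H](O)C(Br)=C1COC1 | intermediate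
12 | [(5R)-4-bromo-5-[(1E)-6-{[tert-butyl(dimethyl)silyl]oxy}-2-methylhex-1-en-1-yl]-2,5-dihydrofuran-3-yl]methanol | CC(C)(C)[Si](C)(C)OCCCC/C(C)=C/[C@H]1OCC(CO)=C1Br | intermediate
13 | tert-butyl({(5R)-4-bromo-5-[(1E)-6-{[tert-butyl(dimethyl)silyl]oxy}-2-methylhex-1-en-1-yl]-2,5-dihydrofuran-3-yl}methoxy)diphenylsilane | CC(C)(C)[Si](C)(C)OCCCC/C(C)=C/[C@H]1OCC(CO[Si](c2ccccc2)(c2ccccc2)C(C)(C)C)=C1Br | intermediate
14 | (5E)-6-[(2R)-3-bromo-4-({[tert-butyl(diphenyl)silyl]oxy}methyl)-2,5-dihydrofuran-2-yl]-5-methylhex-5-en-1-ol | OCCCC/C(C)=C/[C@H]1OCC(CO[Si](c2ccccc2)(c2ccccc2)C(C)(C)C)=C1Br | intermediate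
15 | (5E)-6-[(2R)-3-bromo-4-({[tert-butyl(diphenyl)silyl]oxy}methyl)-2,5-dihydrofuran-2-yl]-5-methylhex-5-enal | O=CCCC/C(C)=C/[C@H]1OCC(CO[Si](c2ccccc2)(c2ccccc2)C(C)(C)C)=C1Br | intermediate
16 | (2S,5E)-6-[(2R)-3-bromo-4-({[tert-butyl(diphenyl)silyl]oxy}methyl)-2,5-dihydrofuran-2-yl]-2-chloro-5-methylhex-5-enal | O=C[C@@H](Cl)CC/C(C)=C/[C@H]1OCC(CO[Si](c2ccccc2)(c2ccccc2)C(C)(C)C)=C1Br | intermediate
17 | (3S,6E)-7-[(2R)-3-bromo-4-({[tert-butyl(diphenyl)silyl]oxy}methyl)-2,5-dihydrofuran-2-yl]-3-chloro-6-methylhept-6-en-2-ol, mixture at C2 of the chain | CC(O)[C@@H](Cl)CC/C(C)=C/[C@H]1OCC(CO[Si](c2ccccc2)(c2ccccc2)C(C)(C)C)=C1Br | intermediate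
18 | (3S,6E)-7-[(2R)-3-bromo-4-({[tert-butyl(diphenyl)silyl]oxy}methyl)-2,5-dihydrofuran-2-yl]-3-chloro-6-methylhept-6-en-2-one | CC(=O)[C@@H](Cl)CC/C(C)=C/[C@H]1OCC(CO[Si](c2ccccc2)(c2ccccc2)C(C)(C)C)=C1Br | intermediate
19 | cyclopropyl methyl ketone | CC(=O)C1CC1 | starting material
20 | 2-cyclopropylbut-3-en-2-ol | C=CC(C)(O)C1CC1 | intermediate
21 | (3E)-6-bromo-3-methylhexa-1,3-diene | BrCC/C=C(C)/C=C | intermediate
22 | [(3E)-4-methylhexa-3,5-dien-1-yl]magnesium bromide | Br[Mg]CC/C=C(C)/C=C | intermediate
23 | dichloro[(3E)-4-methylhexa-3,5-dien-1-yl]cerium | Cl[Ce](Cl)CC/C=C(C)/C=C | intermediate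
24 | tertiary chlorohydrin (7S,8R): adduct of 23 at the carbonyl carbon of 18 | C=C/C(C)=C/CC[C@@](C)(O)[C@@H](Cl)CC/C(C)=C/[C@H]1OCC(CO[Si](c2ccccc2)(c2ccccc2)C(C)(C)C)=C1Br | intermediate
25 | (2R)-3-bromo-4-({[tert-butyl(diphenyl)silyl]oxy}methyl)-2-[(1E)-2-methyl-4-{(2R,3R)-3-methyl-3-[(3E)-4-methylhexa-3,5-dien-1-yl]oxiran-2-yl}but-1-en-1-yl]-2,5-dihydrofuran | C=C/C(C)=C/CC[C@@]1(C)O[C@@H]1CC/C(C)=C/[C@H]1OCC(CO[Si](c2ccccc2)(c2ccccc2)C(C)(C)C)=C1Br | intermediate
26 | B-alkyl-9-BBN from 25 (boron on C14) | C1CCC2CCCC1B2CC/C(C)=C/CC[C@@]1(C)O[C@@H]1CC/C(C)=C/[C@H]1OCC(CO[Si](c2ccccc2)(c2ccccc2)C(C)(C)C)=C1Br | intermediate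
27 | O-TBDPS-deacetyl-lobophynin B | CC(C)(C)[Si](c1ccccc1)(c1ccccc1)OCC1=C2CC/C(C)=C/CC[C@@]3(C)O[C@@H]3CC/C(C)=C/[C@H]2OC1 | intermediate
28 | deacetyl-lobophynin B | OCC1=C2CC/C(C)=C/CC[C@@]3(C)O[C@@H]3CC/C(C)=C/[C@H]2OC1 | intermediate
29 | lobophynin B | CC(=O)OCC1=C2CC/C(C)=C/CC[C@@]3(C)O[C@@H]3CC/C(C)=C/[C@H]2OC1 | target

## Step count and least certain steps

Total: 20 steps. Longest linear sequence: 16 steps (1, 2, 4 to 13, 17 to 20).

**Step 17 (key step).** Enolisation of the chloro ketone by the organometal, or during its preparation in steps 11 to 13, would scramble C7 and with it both oxirane centres. Facial discrimination at a methyl ketone may be incomplete, and the halohydrin salt may rearrange if warmed.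

**Step 18.** Intermolecular coupling may compete with ring closure, and slow oxidative addition at the hindered tetrasubstituted bromide would leave the alkylborane open to protodeboronation or β-hydride loss. Fallback: a base-free Negishi closure. It sets out from 25 and returns at 27. Alkylborane 26 is made as before and converted with NaOMe and iodine into the primary iodide F1. Zinc dust with LiCl inserts into the C–I bond, not the alkenyl bromide, to give the alkylzinc iodide F2, which is cyclised with Pd(OAc)2 and SPhos under high dilution.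

**Step 6.** Both ketone substituents are alkenyl groups, so face discrimination may be poor, and conjugate reduction may compete. Fallback: the stereocentre is set by addition instead of reduction. It sets out from aldehyde 4 and alkyne 6 and returns at 11.
- Me2Zn/ProPhenol-catalysed alkynylation (ligand antipode for Re-face attack) gives the (R)-propargylic alcohol F3.
- Red-Al, then iodine: hydroxyl-directed trans-hydroalumination puts aluminium, then iodine, on C4 cis to C2 and gives the (Z)-iodoalkene F4.
- Negishi methylation (MeZnCl, Pd(PPh3)4) should take the iodide before the hindered bromide and fixes the C3=C4 geometry.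

**Step 7.** Acid may ionise the doubly allylic carbinol (loss of configuration, allylic transposition), or the activated oxetane may oligomerise before the hydroxyl closes. Fallback: the same symmetric-arm logic with an acetonide and a neutral ring closure. It sets out from alkyne 6 and returns at 12.
- 2,2-Dimethyl-1,3-dioxan-5-one F5 is converted as in steps 1 and 2 into the dibromoalkene F6 and the bromo enal F7.
- Alanate 8 (from 6) adds to give the racemic alcohol F8; oxidation gives the dienone F9 and CBS reduction the (R)-alcohol F10.
- Mild hydrolysis (CeCl3·7H2O, oxalic acid, MeCN) gives the triol F11, which keeps its TBS ether.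
- Mitsunobu cyclodehydration (PPh3, DIAD) displaces the primary oxyphosphonium cis to C2 with the C2 hydroxyl, with retention at C2.

## Further compounds

F1 | step 18 | C14 primary iodide from 25 | ICC/C(C)=C/CC[C@@]1(C)O[C@@H]1CC/C(C)=C/[C@H]1OCC(CO[Si](c2ccccc2)(c2ccccc2)C(C)(C)C)=C1Br
F2 | step 18 | C14 alkylzinc iodide from F1 | I[Zn]CC/C(C)=C/CC[C@@]1(C)O[C@@H]1CC/C(C)=C/[C@H]1OCC(CO[Si](c2ccccc2)(c2ccccc2)C(C)(C)C)=C1Br
F3 | step 6 | (2R)-1-bromo-8-{[tert-butyl(dimethyl)silyl]oxy}-1-(oxetan-3-ylidene)oct-3-yn-2-ol | CC(C)(C)[Si](C)(C)OCCCCC#C[C@@H](O)C(Br)=C1COC1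
F4 | step 6 | (2R,3Z)-1-bromo-8-{[tert-butyl(dimethyl)silyl]oxy}-4-iodo-1-(oxetan-3-ylidene)oct-3-en-2-ol | CC(C)(C)[Si](C)(C)OCCCC/C(I)=C/[C@@H](O)C(Br)=C1COC1
F5 | step 7 | 2,2-dimethyl-1,3-dioxan-5-one | CC1(C)OCC(=O)CO1
F6 | step 7 | 5-(dibromomethylidene)-2,2-dimethyl-1,3-dioxane | CC1(C)OCC(=C(Br)Br)CO1
F7 | step 7 | 2-bromo-2-(2,2-dimethyl-1,3-dioxan-5-ylidene)acetaldehyde | CC1(C)OCC(=C(Br)C=O)CO1
F8 | step 7 | rac-(3E)-1-bromo-8-{[tert-butyl(dimethyl)silyl]oxy}-1-(2,2-dimethyl-1,3-dioxan-5-ylidene)-4-methyloct-3-en-2-ol | CC(C)(C)[Si](C)(C)OCCCC/C(C)=C/C(O)C(Br)=C1COC(C)(C)OC1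
F9 | step 7 | (3E)-1-bromo-8-{[tert-butyl(dimethyl)silyl]oxy}-1-(2,2-dimethyl-1,3-dioxan-5-ylidene)-4-methyloct-3-en-2-one | CC(C)(C)[Si](C)(C)OCCCC/C(C)=C/C(=O)C(Br)=C1COC(C)(C)OC1
F10 | step 7 | (2R,3E)-1-bromo-8-{[tert-butyl(dimethyl)silyl]oxy}-1-(2,2-dimethyl-1,3-dioxan-5-ylidene)-4-methyloct-3-en-2-ol | CC(C)(C)[Si](C)(C)OCCCC/C(C)=C/[C@@H](O)C(Br)=C1COC(C)(C)OC1
F11 | step 7 | (4R,5E)-3-bromo-10-{[tert-butyl(dimethyl)silyl]oxy}-2-(hydroxymethyl)-6-methyldeca-2,5-diene-1,4-diol | CC(C)(C)[Si](C)(C)OCCCC/C(C)=C/[C@@H](O)C(Br)=C(CO)CO
A1 | alternative 1 | 17-membered propargyl allyl ether (oxygen between C2 and C16, C3≡C4 alkyne, C17 as TBS ether) | CC(C)(C)[Si](C)(C)OC/C1=C/CC/C(C)=C/CC[C@@]2(C)O[C@@H]2CCC#CCOC1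
A2 | alternative 1 | 14-membered propargylic alcohol with exocyclic C15=C16 methylene | C=C(CO[Si](C)(C)C(C)(C)C)[C@H]1CC/C(C)=C/CC[C@@]2(C)O[C@@H]2CCC#C[C@H]1O
A3 | alternative 2 | C2 propargylic alcohol (C5 as TBS ether, C17 as p-methoxybenzyl ether) | O[C@H](/C=C(C)/CO[Si](C)(C)C(C)(C)C)C#CCOCc1ccc(OC)cc1
A4 | alternative 2 | C14 Grignard reagent (C6 as TBDPS ether) | Br[Mg]CC/C(C)=C/CC/C(C)=C/CO[Si](c1ccccc1)(c1ccccc1)C(C)(C)C
A5 | alternative 2 | butenolide (C16 carbonyl) carrying both side chains | O=C1O[C@H](/C=C(C)/CO[Si](C)(C)C(C)(C)C)C(CC/C(C)=C/CC/C(C)=C/CO[Si](c2ccccc2)(c2ccccc2)C(C)(C)C)=C1COCc1ccc(OC)cc1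
A6 | alternative 3 | macrocyclic allenol (C1 vinylidene, C2 hydroxyl) | C=C=C1CC/C(C)=C/CC[C@@]2(C)O[C@@H]2CC/C(C)=C/[C@H]1O
A7 | alternative 3 | macrocyclic methyl 2,5-dihydrofuran-3-carboxylate (C17 as ester) | COC(=O)C1=C2CC/C(C)=C/CC[C@@]3(C)O[C@@H]3CC/C(C)=C/[C@H]2OC1
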